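## The problem

Compound 29 is a sesquilignan. A trans-2-aryl-3-(hydroxymethyl)-7-methoxy-2,3-dihydrobenzofuran is joined through one methylene at C-5 to C-α of a γ-butyrolactone, and C-β of that lactone carries a secondary benzylic carbinol. The five stereocentres form two clusters separated by that methylene: C-2/C-3 of the dihydrobenzofuran (2S,3R, trans) and the contiguous triad C-α (3R), C-β (4R) and carbinol carbon (R). Each cluster needs its own source of absolute configuration. Within the triad the carbinol centre can control C-β if the two are tied into a small ring, and C-α is enolisable and trans to C-β, so it can be left to equilibration. Within the benzofuran, C-3 is epimerisable while it bears an ester, so only C-2 must be set by a reagent. Three places are fragile. The para-oxygenated benzylic alcohol ionises under acid and, once its phenol is free, loses water under base through a quinone methide. The lactone can migrate onto the carbinol oxygen. The benzofuran C-2–O bond is a benzylic ether. The phenols must therefore stay capped until a neutral last step, and nothing strongly acidic may follow formation of the carbinol. The key step rests on one feature: the carbinol oxygen and the lactone OCH2 carbon are 1,3 to each other across C-β (O–CH(Ar)–C-β–CH2–O), and C-β is also the β-carbon of the C-α–C=O unit. With the lactone carbonyl unmasked as an α,β-unsaturated ester, a one-carbon radical held on the carbinol oxygen by silicon reaches C-β through a five-membered ring (O, Si, CH2, C-β, carbinol carbon), and the silicon is later exchanged for the lactone oxygen.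

## Retrosynthesis

**29 ⇒ 28 ⇒ 27 (protecting groups).** The last bonds cut are the two aryl O–benzyl bonds of 28 and, before that, the primary O–Si bond of 27. Benzyl is chosen for the phenols because aryl silyl ethers would not survive the fluoride/peroxide oxidation or the basic steps, and a free para-hydroxybenzyl alcohol would not survive base. Hydrogenolysis is neutral and is placed last; it must stop before the benzylic alcohol or the C-2–O bond reacts. The primary alcohol is carried as a TBS ether so that only fast-cleaving aryl benzyl ethers remain for that step.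

**27 ⇒ 25 ⇒ 24 (lactone and OCH2 oxygen).** The lactone acyl–oxygen bond is cut to the dihydroxy ester 25, and the primary hydroxyl is traced back to a C–Si bond in the 1,2-oxasilolane 24. This removes the lactone ring and makes C-α inconsequential, since the trans lactone is the thermodynamic epimer. The forward steps must oxidise C–Si without touching the other silyl ether and must close the lactone through the primary, not the secondary, hydroxyl.

**24 ⇒ 23 (key cut, C-β–CH2).** The C-β–CH2 bond is cut, giving the (bromomethyl)dimethylsilyl ether 23 of a γ-hydroxy enoate. The neighbouring cut at C-α–CH2(benzofuran) leaves C-β unsolved. An untethered hydroxymethyl nucleophile would be expected to add anti to the γ-oxygen of an E enoate, which is the wrong relative configuration, whereas the tether enforces the required syn delivery. The precursor has one stereocentre fewer in the triad and no ring. The forward reaction must cyclise faster than it is reduced and must place aryl and side chain trans on the new ring.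

**23 ⇒ 21 + 22 (O–Si).** Cutting the silyl ether gives the allylic alcohol 21 and commercial chlorosilane 22. Nothing else in 21 has a free hydroxyl, so the silylation needs no selectivity.

**21 ⇒ 20 + 6 (CH2–C-α).** The bond between the benzylic methylene and the alkene carbon is cut, giving benzylic boronate 20 and (Z)-α-iodo enoate 6, to be joined by an sp3–sp2 Suzuki–Miyaura coupling. Two neighbouring cuts through the C=C bond were weighed:
- An olefin cross-metathesis would have to unite a 1,1-disubstituted, electron-poor alkene with a secondary aryl allylic alcohol. That is a slow pairing, and ruthenium alkylidenes also isomerise such alcohols to ketones.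
- A Wittig-type olefination would need an α-aryl-α-oxy aldehyde that racemises easily.

The chosen cut divides the molecule into halves of similar size, each with one stereocluster. It fixes the alkene geometry in the iodide, whose ester is trans to the carbinol carbon so the free alcohol cannot close to a butenolide.

**6 ⇒ 4 ⇒ 1 + 2 (iodide and carbinol).** The C–I and C-3–H bonds are traced to the alkyne of 4 by trans-hydroalumination/iodination directed by the propargylic alkoxide. The carbinol C–C bond is then cut to aldehyde 1 and methyl propiolate 2. One catalytic asymmetric alkynylation sets the only reagent-controlled centre of the lactone half.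

**20 ⇒ 16 + 17 (benzylic carbon).** The aryl–CH2 bond is cut, giving aryl bromide 16 and chloromethylboronate 17. The one-carbon homologation happens on boron after bromine–lithium exchange, which avoids a separate formylation, reduction and halogenation.

**16 ⇒ 15 ⇒ 14 ⇒ 12 (dihydrofuran ring).** After functional-group changes (silyl ether, alcohol, ester) the C-2–C-3 bond is cut, giving aryl diazoacetate 12, whose carbenoid inserts into the benzylic ether C–H bond. This closes the ring and sets C-2 under catalyst control in a non-ionising step. C-3 is then corrected to trans by base. An aldol/cyclisation sequence would need more steps and an acid-mediated ring closure.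

**12 ⇒ 10 + 11; 10 ⇒ 8 + 9; 8 ⇒ 7.** The aryl–C(N2) bond is cut to aryl iodide 10 and methyl diazoacetate 11, the ether C–O bond to phenol 8 and benzylic alcohol 9, and the C–I bond to commercial 4-bromo-2-methoxyphenol 7. The bromine blocks the para position during iodination and later becomes the handle for the benzylic boronate.

## Roads not taken

**Alternative 1:** The cut goes through the lactone C-α–C-β bond together with a temporary bond between C-α and the carbinol carbon. Cinnamyl methyl diazomalonate A1 would be cyclised by a chiral bis(oxazoline) complex of CuOTf to the cyclopropane-fused lactone A2. An oxygen nucleophile would then open the three-membered ring at the benzylic carbon with inversion, the benzofuran half would be attached by alkylation of the resulting malonate-type lactone, and the extra ester would be removed.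
- Merits: one catalytic step builds the lactone ring, the C-α–C-β bond and both the C-β and carbinol centres from an achiral precursor. There is never a doubt which oxygen ends in the lactone. The fragment union is a robust soft-enolate alkylation, and no tin is used.
- Weak points: allyl diazomalonates are poor substrates for high enantioselectivity in copper-catalysed intramolecular cyclopropanation. The ring opening of a donor–acceptor cyclopropane with a 4-oxygenated aryl donor tends toward an ion-pair pathway, so inversion at the carbinol carbon is not assured and oxygen nucleophiles are sluggish. The later hot dealkoxycarbonylation sits next to a β-benzylic oxygen substituent that can eliminate.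
- Comparison: on convergence and on lactone regiochemistry this road is the better one. The chosen plan sets against it a carbinol centre made by a separate catalyst-controlled carbonyl addition that is never again a site of substitution, and a C-β centre that follows from it through a geometrically constrained ring closure.

**Alternative 2:** The lactone oxygen is excised, giving the 3-substituted cyclobutanone A3. Aqueous H2O2 with a chiral phosphoric acid, or a Baeyer–Villiger monooxygenase, would insert oxygen next to one of the two ring methylenes and give lactone A4 with the C-β centre. The benzofuranylmethyl group would then be introduced by trans-selective enolate alkylation.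
- Merits: a clean, metal-free ring expansion; the last C–C bond is classical lignan chemistry that sets C-α trans directly, with no equilibration step and no tin. The step count is about equal to the chosen plan.
- Weak points: A3 already carries the carbinol stereocentre, so the two methylenes are diastereotopic and the catalyst must override or cooperate with a centre one bond from the prochiral carbon. The known organocatalytic systems perform best with 3-aryl cyclobutanones, not with branched 3-alkyl ones. The carbinol and C-β are set by two independent asymmetric events. Peroxide with a strong Brønsted acid meets an electron-rich benzylic silyl ether.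
- Comparison: on convergence this road is at least as good. The chosen plan sets against it that a single catalyst-made centre dictates C-β by substrate control through a five-membered transition state, and that no oxidant stronger than buffered peroxide touches the electron-rich arenes.

**Alternative 3:** This road concerns the other half. The benzofuran C-3–C-3a bond is traced to a 1,2-shift of the fused arene in (2S)-flavanone A5. PhI(OAc)2 with H2SO4 in trimethyl orthoformate would contract the pyranone to the trans dihydrobenzofuran ester A6, the former carbonyl carbon becoming the methyl ester.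
- Merits: the trans ester arises directly and no diazo compound or rhodium catalyst is needed. From an o-hydroxyacetophenone the sequence is about one step shorter than steps 3–6 here. These are real advantages.
- Weak points: a flavanone with an electron-rich 2-aryl group opens to the chalcone or ionises at C-2 under H2SO4, which erodes the only reagent-set centre. With trivalent iodine an electron-rich 2-aryl group also favours the competing 2,3-aryl shift and dehydrogenation. An aryl silyl ether would not survive the acid. The lactone half is left unsolved.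
- Comparison: the chosen route sets against the shorter sequence a C-2 centre created by catalyst-controlled C–H insertion under neutral conditions, with the benzylic ether never exposed to strong acid.

Key step: step 12

Remark: the sense of induction in steps 1 and 6 is assigned by analogy with simpler aryl aldehydes and aryl benzyl ethers; should a first run show the opposite sense, the antipodal ligand ((S)-BINOL, Rh2(S-PTTL)4) is used and nothing else changes.

Abbreviations used in names: Ar = 4-(benzyloxy)-3-methoxyphenyl; TBS = tert-butyldimethylsilyl; TES = triethylsilyl; Bpin = 4,4,5,5-tetramethyl-1,3,2-dioxaborolan-2-yl; BF = (2S,3R)-2-Ar-3-(TBSO-methyl)-7-methoxy-2,3-dihydro-1-benzofuran-5-yl.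

## Route

Step 1
Reactants: 1 4-(benzyloxy)-3-methoxybenzaldehyde; 2 methyl propiolate
Product: 4 methyl (4S)-4-Ar-4-hydroxybut-2-ynoate, via alkynylzinc 3 (not isolated)
Conditions: 2, Et2Zn, (R)-BINOL (40 mol %), HMPA, CH2Cl2, rt; then Ti(OiPr)4; then 1, rt; aq. NH4Cl
Reagents that add atoms: none
Why: Titanium–BINOLate-catalysed addition of the alkynylzinc formed from 2 and Et2Zn to an aryl aldehyde (asymmetric alkynylation); the catalyst selects the aldehyde face and sets the carbinol centre, which is S here only because the alkynyl carbon outranks the aryl group.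

Step 2
Reactants: 4 methyl (4S)-4-Ar-4-hydroxybut-2-ynoate
Product: 6 methyl (2Z,4R)-4-Ar-4-hydroxy-2-iodobut-2-enoate, via cyclic alkenylaluminate 5 (not isolated)
Conditions: NaAlH2(OCH2CH2OMe)2 (Red-Al), THF, −72 °C; then I2, −72 → −20 °C; aq. potassium sodium tartrate, Na2S2O3
Reagents that add atoms: iodine, II
Why: trans-Hydroalumination of a propargylic alkoxide: aluminium bound to the alkoxide delivers hydride to C-3 and ends on C-2 inside a five-membered chelate, so iodinolysis with retention should give the Z iodide with the ester trans to the carbinol carbon (no butenolide can form) and leave the stereocentre untouched.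

Step 3
Reactants: 7 4-bromo-2-methoxyphenol
Product: 8 4-bromo-2-iodo-6-methoxyphenol
Conditions: NaI, aq. NaOCl, NaOH, MeOH, 0 °C; then dil. HCl
Reagents that add atoms: sodium iodide, [Na+].[I-]
Why: Electrophilic iodination of the phenoxide; the para position is blocked by bromine and the phenoxide oxygen directs more strongly than the methoxy group, so iodine should enter ortho to oxygen.

Step 4
Reactants: 8 4-bromo-2-iodo-6-methoxyphenol; 9 [4-(benzyloxy)-3-methoxyphenyl]methanol
Product: 10 2-(Ar-methoxy)-5-bromo-1-iodo-3-methoxybenzene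
Conditions: PPh3, DIAD, THF, 0 °C → rt
Reagents that add atoms: none
Why: Mitsunobu etherification of an acidic, ortho-halogenated phenol with a primary benzylic alcohol under neutral conditions.

Step 5
Reactants: 10 2-(Ar-methoxy)-5-bromo-1-iodo-3-methoxybenzene; 11 methyl diazoacetate
Product: 12 methyl 2-[2-(Ar-methoxy)-5-bromo-3-methoxyphenyl]-2-diazoacetate
Conditions: Pd(PPh3)4 (5 mol %), Ag2CO3 (0.5 equiv), Et3N, toluene, rt (11 as a dilute solution)
Reagents that add atoms: none
Why: Zerovalent-palladium-catalysed cross-coupling of an aryl iodide with an alkyl diazoacetate with retention of the diazo group; oxidative addition at room temperature should discriminate C–I from C–Br.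

Step 6
Reactants: 12 methyl 2-[2-(Ar-methoxy)-5-bromo-3-methoxyphenyl]-2-diazoacetate
Product: 14 methyl (2S,3S)-2-Ar-5-bromo-7-methoxy-2,3-dihydro-1-benzofuran-3-carboxylate (trans), via cis ester 13 (not isolated)
Conditions: Rh2(R-PTTL)4 [dirhodium tetrakis(N-phthaloyl-(R)-tert-leucinate)] (1 mol %), toluene, −60 °C; then NaOMe (cat.), MeOH, 0 °C → rt
Reagents that add atoms: none
Why: Dirhodium carbenoid 1,5-insertion into the benzylic ether C–H bond closes the dihydrofuran (C-2–C-3 bond) and gives the cis ester under kinetic control, the chiral carboxylate ligands deciding C-2; methoxide then epimerises the enolisable C-3 to the more stable trans ester without touching C-2.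

Step 7
Reactants: 14 methyl (2S,3S)-2-Ar-5-bromo-7-methoxy-2,3-dihydro-1-benzofuran-3-carboxylate
Product: 15 [(2S,3R)-2-Ar-5-bromo-7-methoxy-2,3-dihydro-1-benzofuran-3-yl]methanol
Conditions: LiAlH4, THF, 0 °C
Reagents that add atoms: none
Why: Hydride reduction of the ester to the primary alcohol; the aryl bromide and benzyl ethers are inert at 0 °C, and C-3 is no longer enolisable afterwards.

Step 8
Reactants: 15 [(2S,3R)-2-Ar-5-bromo-7-methoxy-2,3-dihydro-1-benzofuran-3-yl]methanol
Product: 16 (2S,3R)-2-Ar-5-bromo-3-(TBSO-methyl)-7-methoxy-2,3-dihydro-1-benzofuran (BF-Br)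
Conditions: TBSCl, imidazole, DMF, rt
Reagents that add atoms: tert-butyldimethylsilyl chloride, CC(C)(C)[Si](C)(C)Cl
Why: Standard silylation of the primary alcohol; the TBS ether should survive the organolithium, the buffered peroxide and DBU, and is removed before the phenols are freed.

Step 9
Reactants: 16 BF-Br; 17 2-(chloromethyl)-4,4,5,5-tetramethyl-1,3,2-dioxaborolane
Product: 20 BF-CH2-Bpin (benzylic pinacol boronate), via aryllithium 18 (not isolated), via chloromethyl borate 19 (not isolated)
Conditions: n-BuLi, THF, −78 °C; then 17, −78 °C → rt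
Reagents that add atoms: none
Why: Bromine–lithium exchange, capture of the aryllithium by the boronic ester and 1,2-aryl shift from boron to carbon with loss of chloride (Matteson homologation) should give the benzylic boronate in one flask.

Step 10
Reactants: 20 BF-CH2-Bpin; 6 methyl (2Z,4R)-4-Ar-4-hydroxy-2-iodobut-2-enoate
Product: 21 methyl (2E,4R)-4-Ar-2-(BF-methyl)-4-hydroxybut-2-enoate
Conditions: PdCl2(dppf) (5 mol %), K3PO4, THF/H2O (10:1), 55 °C
Reagents that add atoms: none
Why: Suzuki–Miyaura coupling of a primary benzylic boronic ester with an activated alkenyl iodide; oxidative addition and reductive elimination retain the alkene geometry, so the benzyl group ends cis to the carbinol carbon and the ester trans (E), and the free hydroxyl is tolerated.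

Step 11
Reactants: 21 methyl (2E,4R)-4-Ar-2-(BF-methyl)-4-hydroxybut-2-enoate; 22 (bromomethyl)chlorodimethylsilane
Product: 23 methyl (2E,4R)-4-Ar-2-(BF-methyl)-4-{[(bromomethyl)dimethylsilyl]oxy}but-2-enoate
Conditions: Et3N, DMAP (cat.), CH2Cl2, 0 °C; rapid filtration through Et3N-deactivated silica
Reagents that add atoms: none
Why: Silylation of the only free hydroxyl with the chlorosilane; the product is about as labile as a trimethylsilyl ether and is therefore used directly.

Step 12
Reactants: 23 methyl (2E,4R)-4-Ar-2-(BF-methyl)-4-{[(bromomethyl)dimethylsilyl]oxy}but-2-enoate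
Product: 24 methyl (2R)-2-[(4S,5R)-5-Ar-2,2-dimethyl-1,2-oxasilolan-4-yl]-3-BF-propanoate (2R epimer drawn; the 2S epimer is expected alongside)
Conditions: Bu3SnH (1.5 equiv), AIBN (0.2 equiv), syringe pump over 6 h, benzene (0.01 M), 80 °C
Reagents that add atoms: none
Why: The tributyltin radical abstracts bromine to give a nucleophilic α-silyl methyl radical held on the carbinol oxygen; it adds to C-3 of the enoate (the β-carbon), and the ester-stabilised tertiary radical at C-2 takes hydrogen from Bu3SnH, which carries the chain. The closest known reaction type is the radical cyclisation of (bromomethyl)dimethylsilyl ethers of allylic alcohols, used with a later Tamao oxidation to make 1,3-diols. The 1,2-oxasilolane closes in the 5-exo-trig mode; the 6-endo mode would need attack at the fully substituted, polarity-mismatched α-carbon. C-4 of the oxasilolane (the future C-β) is controlled by the carbinol centre: in the chair-like transition state the carbinol hydrogen eclipses the alkene to avoid A(1,3) strain with the cis benzofuranylmethyl group, the aryl group lies pseudo-equatorial and away from the forming bond, and the ring should close with aryl and side chain trans (4S,5R; S only because silicon outranks oxygen). C-2 of the propanoate (C-α) is set by hydrogen transfer to an acyclic radical with little bias, so a mixture of epimers is expected and is corrected in step 14. The selectivities needed are cyclisation over direct reduction, secured by slow stannane addition at high dilution, and the facial selectivity, secured by the trisubstituted alkene.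

Step 13
Reactants: 24 methyl (2R)-2-[(4S,5R)-5-Ar-2,2-dimethyl-1,2-oxasilolan-4-yl]-3-BF-propanoate
Product: 25 methyl (2R,3R,4R)-4-Ar-2-(BF-methyl)-4-hydroxy-3-(hydroxymethyl)butanoate (with its C-2 epimer; any lactone already formed is carried on)
Conditions: 30% H2O2, KF, KHCO3, THF/MeOH (1:1), rt
Reagents that add atoms: hydrogen peroxide, OO
Why: Tamao oxidation: activated peroxide inserts oxygen into the C–Si bond and the Si–O bond is hydrolysed, giving the 1,3-diol; benzyl ethers and the primary TBS ether tolerate these conditions, which is the reason the phenols are not carried as silyl ethers.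

Step 14
Reactants: 25 methyl (2R,3R,4R)-4-Ar-2-(BF-methyl)-4-hydroxy-3-(hydroxymethyl)butanoate
Product: 27 (3R,4R)-4-[(R)-Ar(hydroxy)methyl]-3-(BF-methyl)oxolan-2-one, via cis lactone 26 (not isolated)
Conditions: DBU, toluene, 60 °C
Reagents that add atoms: none
Why: Base-catalysed lactonisation of the primary hydroxyl onto the methyl ester followed by enolate equilibration of C-α to the trans lactone; closure through the secondary carbinol is slower and would place aryl and hydroxymethyl cis on the ring, so the primary lactone should be favoured kinetically and thermodynamically.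

Step 15
Reactants: 27 (3R,4R)-4-[(R)-Ar(hydroxy)methyl]-3-(BF-methyl)oxolan-2-one
Product: 28 (3R,4R)-4-[(R)-Ar(hydroxy)methyl]-3-{[(2S,3R)-2-Ar-3-(hydroxymethyl)-7-methoxy-2,3-dihydro-1-benzofuran-5-yl]methyl}oxolan-2-one
Conditions: Bu4NF, AcOH (1:1), THF, 0 °C → rt
Reagents that add atoms: none
Why: Acetic-acid-buffered fluoride cleaves the primary TBS ether without lactone migration or epimerisation; the phenols are still benzylated, so no quinone methide can form.

Step 16
Reactants: 28 (3R,4R)-4-[(R)-Ar(hydroxy)methyl]-3-{[(2S,3R)-2-Ar-3-(hydroxymethyl)-7-methoxy-2,3-dihydro-1-benzofuran-5-yl]methyl}oxolan-2-one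
Product: 29 (3R,4R)-4-[(R)-hydroxy(4-hydroxy-3-methoxyphenyl)methyl]-3-{[(2S,3R)-2-(4-hydroxy-3-methoxyphenyl)-3-(hydroxymethyl)-7-methoxy-2,3-dihydro-1-benzofuran-5-yl]methyl}oxolan-2-one (CNP0233460.1)
Conditions: H2 (1 atm), 10% Pd/C, EtOAc/EtOH, rt
Reagents that add atoms: none
Why: Hydrogenolysis of the two aryl benzyl ethers under neutral conditions; aryl benzyl ethers cleave much faster than the benzylic alcohol or the benzylic C-2–O bond, and the reaction is stopped as soon as both are gone.

## Compound list

1 | 4-(benzyloxy)-3-methoxybenzaldehyde | COc1cc(C=O)ccc1OCc1ccccc1 | starting material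
2 | methyl prop-2-ynoate (methyl propiolate) | C#CC(=O)OC | starting material
3 | ethyl(3-methoxy-3-oxoprop-1-yn-1-yl)zinc (not isolated) | CC[Zn]C#CC(=O)OC | intermediate
4 | methyl (4S)-4-[4-(benzyloxy)-3-methoxyphenyl]-4-hydroxybut-2-ynoate | COC(=O)C#C[C@@H](O)c1ccc(OCc2ccccc2)c(OC)c1 | intermediate
5 | sodium alkenylaluminate chelate: Al on C-2 of the (Z)-enoate and on the carbinol oxygen, two 2-methoxyethoxy ligands (not isolated) | [Na+].COCCO[Al-]1(OCCOC)O[C@H](C=C1C(=O)OC)c1ccc(OCc2ccccc2)c(OC)c1 | intermediate
6 | methyl (2Z,4R)-4-[4-(benzyloxy)-3-methoxyphenyl]-4-hydroxy-2-iodobut-2-enoate | COC(=O)/C(I)=C/[C@@H](O)c1ccc(OCc2ccccc2)c(OC)c1 | intermediate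
7 | 4-bromo-2-methoxyphenol | COc1cc(Br)ccc1O | starting material
8 | 4-bromo-2-iodo-6-methoxyphenol | COc1cc(Br)cc(I)c1O | intermediate
9 | [4-(benzyloxy)-3-methoxyphenyl]methanol | COc1cc(CO)ccc1OCc1ccccc1 | starting material
10 | 2-{[4-(benzyloxy)-3-methoxyphenyl]methoxy}-5-bromo-1-iodo-3-methoxybenzene | COc1cc(Br)cc(I)c1OCc1ccc(OCc2ccccc2)c(OC)c1 | intermediate
11 | methyl diazoacetate | COC(=O)C=[N+]=[N-] | starting material
12 | methyl 2-(2-{[4-(benzyloxy)-3-methoxyphenyl]methoxy}-5-bromo-3-methoxyphenyl)-2-diazoacetate | COC(=O)C(=[N+]=[N-])c1cc(Br)cc(OC)c1OCc1ccc(OCc2ccccc2)c(OC)c1 | intermediate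
13 | methyl (2S,3R)-2-Ar-5-bromo-7-methoxy-2,3-dihydro-1-benzofuran-3-carboxylate, cis (not isolated) | COc1cc([C@H]2Oc3c(OC)cc(Br)cc3[C@H]2C(=O)OC)ccc1OCc1ccccc1 | intermediate
14 | methyl (2S,3S)-2-Ar-5-bromo-7-methoxy-2,3-dihydro-1-benzofuran-3-carboxylate, trans | COc1cc([C@H]2Oc3c(OC)cc(Br)cc3[C@@H]2C(=O)OC)ccc1OCc1ccccc1 | intermediate
15 | [(2S,3R)-2-Ar-5-bromo-7-methoxy-2,3-dihydro-1-benzofuran-3-yl]methanol | COc1cc([C@H]2Oc3c(OC)cc(Br)cc3[C@@H]2CO)ccc1OCc1ccccc1 | intermediate
16 | (2S,3R)-2-Ar-5-bromo-3-{[tert-butyl(dimethyl)silyl]oxymethyl}-7-methoxy-2,3-dihydro-1-benzofuran (BF-Br) | COc1cc([C@H]2Oc3c(OC)cc(Br)cc3[C@@H]2CO[Si](C)(C)C(C)(C)C)ccc1OCc1ccccc1 | intermediate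
17 | 2-(chloromethyl)-4,4,5,5-tetramethyl-1,3,2-dioxaborolane | ClCB1OC(C)(C)C(C)(C)O1 | starting material
18 | BF-Li, the 5-lithio derivative of 16 (not isolated) | COc1cc([C@H]2Oc3c(OC)cc([Li])cc3[C@@H]2CO[Si](C)(C)C(C)(C)C)ccc1OCc1ccccc1 | intermediate
19 | lithium BF(chloromethyl) pinacol borate (not isolated) | [Li+].COc1cc([C@H]2Oc3c(OC)cc([B-]4(CCl)OC(C)(C)C(C)(C)O4)cc3[C@@H]2CO[Si](C)(C)C(C)(C)C)ccc1OCc1ccccc1 | intermediate
20 | BF-CH2-Bpin, the 5-[(pinacolboryl)methyl] compound | COc1cc([C@H]2Oc3c(OC)cc(CB4OC(C)(C)C(C)(C)O4)cc3[C@@H]2CO[Si](C)(C)C(C)(C)C)ccc1OCc1ccccc1 | intermediate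
21 | methyl (2E,4R)-4-Ar-2-(BF-methyl)-4-hydroxybut-2-enoate | COc1cc([C@H]2Oc3c(OC)cc(C/C(C(=O)OC)=C\[C@@H](O)c4ccc(OCc5ccccc5)c(OC)c4)cc3[C@@H]2CO[Si](C)(C)C(C)(C)C)ccc1OCc1ccccc1 | intermediate
22 | (bromomethyl)chlorodimethylsilane | C[Si](C)(Cl)CBr | starting material
23 | methyl (2E,4R)-4-Ar-2-(BF-methyl)-4-{[(bromomethyl)dimethylsilyl]oxy}but-2-enoate | COc1cc([C@H]2Oc3c(OC)cc(C/C(C(=O)OC)=C\[C@@H](O[Si](C)(C)CBr)c4ccc(OCc5ccccc5)c(OC)c4)cc3[C@@H]2CO[Si](C)(C)C(C)(C)C)ccc1OCc1ccccc1 | intermediate
24 | methyl (2R)-2-[(4S,5R)-5-Ar-2,2-dimethyl-1,2-oxasilolan-4-yl]-3-BF-propanoate (2R epimer drawn; 2S epimer expected alongside) | COc1cc([C@H]2Oc3c(OC)cc(C[C@@H](C(=O)OC)[C@@H]4C[Si](C)(C)O[C@H]4c4ccc(OCc5ccccc5)c(OC)c4)cc3[C@@H]2CO[Si](C)(C)C(C)(C)C)ccc1OCc1ccccc1 | intermediate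
25 | methyl (2R,3R,4R)-4-Ar-2-(BF-methyl)-4-hydroxy-3-(hydroxymethyl)butanoate (2R epimer drawn; 2S epimer expected alongside) | COc1cc([C@H]2Oc3c(OC)cc(C[C@@H](C(=O)OC)[C@H](CO)[C@@H](O)c4ccc(OCc5ccccc5)c(OC)c4)cc3[C@@H]2CO[Si](C)(C)C(C)(C)C)ccc1OCc1ccccc1 | intermediate
26 | (3S,4R)-4-[(R)-Ar(hydroxy)methyl]-3-(BF-methyl)oxolan-2-one, cis lactone (not isolated) | COc1cc([C@H]2Oc3c(OC)cc(C[C@@H]4C(=O)OC[C@@H]4[C@@H](O)c4ccc(OCc5ccccc5)c(OC)c4)cc3[C@@H]2CO[Si](C)(C)C(C)(C)C)ccc1OCc1ccccc1 | intermediate
27 | (3R,4R)-4-[(R)-Ar(hydroxy)methyl]-3-(BF-methyl)oxolan-2-one, trans lactone | COc1cc([C@H]2Oc3c(OC)cc(C[C@H]4C(=O)OC[C@@H]4[C@@H](O)c4ccc(OCc5ccccc5)c(OC)c4)cc3[C@@H]2CO[Si](C)(C)C(C)(C)C)ccc1OCc1ccccc1 | intermediate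
28 | (3R,4R)-4-[(R)-Ar(hydroxy)methyl]-3-{[(2S,3R)-2-Ar-3-(hydroxymethyl)-7-methoxy-2,3-dihydro-1-benzofuran-5-yl]methyl}oxolan-2-one | COc1cc([C@H]2Oc3c(OC)cc(C[C@H]4C(=O)OC[C@@H]4[C@@H](O)c4ccc(OCc5ccccc5)c(OC)c4)cc3[C@@H]2CO)ccc1OCc1ccccc1 | intermediate
29 | (3R,4R)-4-[(R)-hydroxy(4-hydroxy-3-methoxyphenyl)methyl]-3-{[(2S,3R)-2-(4-hydroxy-3-methoxyphenyl)-3-(hydroxymethyl)-7-methoxy-2,3-dihydro-1-benzofuran-5-yl]methyl}oxolan-2-one | COc1cc([C@H]2Oc3c(OC)cc(C[C@H]4C(=O)OC[C@@H]4[C@@H](O)c4ccc(O)c(OC)c4)cc3[C@@H]2CO)ccc1O | target

## Step count and least certain steps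

Total: 16 steps. Longest linear sequence: 14 steps (7 → 29, steps 3–16); the iodide branch (steps 1–2) joins at step 10.

**Step 12 (key step).** The most likely failure is hydrogen transfer from the stannane to the α-silyl radical before it closes onto the crowded β-carbon. A second possibility is erosion of facial selectivity, because the aryl group and the benzofuranylmethyl group both press on the transition state. The fallback keeps the silicon-tethered delivery but applies it to the less hindered, α-unsubstituted acceptor and attaches the benzofuran half afterwards by lactone alkylation. It sets out from 4 and from 20 and comes back at 28.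
- Alkyne 4 is reduced with NaAlH2(OCH2CH2OMe)2 and quenched with aqueous acid to give methyl (2E,4R)-4-Ar-4-hydroxybut-2-enoate F1.
- F1 is silylated with 22 to the (bromomethyl)dimethylsilyl ether F2 and cyclised with Bu3SnH/AIBN to the oxasilolane acetate F3.
- Tamao oxidation gives the dihydroxy ester F4, which closes under the basic conditions to the hydroxy lactone F5; TESCl/imidazole gives the TES ether F6.
- Separately, boronate 20 is oxidised with NaBO3·4H2O to the benzylic alcohol F7 and converted with CBr4/PPh3 into the benzylic bromide F8.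
- Deprotonation of F6 with LiN(SiMe3)2 at −78 °C and alkylation with F8 should occur trans to the β-substituent and give the bis-silylated trans lactone F9.
- Buffered Bu4NF removes both silyl groups and delivers 28.

**Step 10.** The most likely failure is protodeboronation of the benzylic boronate, or transmetalation too slow to outrun base-induced isomerisation of the γ-hydroxy enoate to a γ-keto ester. The fallback is a Negishi coupling; it sets out from 20 and 6 and comes back at 21.
- Bromide F8, made from 20 as described above, is inserted with Zn dust/LiCl in THF at 0 °C to give the benzylzinc bromide F10.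
- Iodide 6 is protected with TESCl/imidazole as the TES ether F11.
- Pd(PPh3)4 in THF at rt couples the two to the TES-protected enoate F12.
- HF·pyridine in THF/pyridine at 0 °C removes the secondary TES group in preference to the primary TBS group and returns 21.

**Step 2.** The most likely failure is protonation of the alkenylaluminate before iodine capture, or reduction of the ester by excess hydride. The fallback abandons the iodide. Alkyne 4 is reduced and quenched with acid to enoate F1, and the material is carried through the sequence F2 → F9 described for step 12. It sets out from 4 and comes back at 28.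

**Step 6.** The most likely failure is insufficient or reversed enantioselection, because the methoxy group flanking the ether oxygen changes how the benzyloxy group sits in the catalyst pocket. The fallback is classical resolution; it sets out from 12 and comes back at 15.
- Insertion with achiral Rh2(OAc)4 and methoxide epimerisation give the racemic series: cis ester 13 with its enantiomer F13, then trans ester 14 with its enantiomer F14.
- LiOH hydrolysis gives the trans acid, which is resolved by crystallisation of its 1-phenylethylammonium salt into the (2S,3S) acid F15 and its enantiomer F16.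
- BH3·SMe2 reduces F15 to 15.

## Further compounds

F1 | step 12 | methyl (2E,4R)-4-[4-(benzyloxy)-3-methoxyphenyl]-4-hydroxybut-2-enoate | COC(=O)/C=C/[C@@H](O)c1ccc(OCc2ccccc2)c(OC)c1
F2 | step 12 | methyl (2E,4R)-4-[4-(benzyloxy)-3-methoxyphenyl]-4-{[(bromomethyl)dimethylsilyl]oxy}but-2-enoate | COC(=O)/C=C/[C@@H](O[Si](C)(C)CBr)c1ccc(OCc2ccccc2)c(OC)c1
F3 | step 12 | methyl 2-[(4S,5R)-5-[4-(benzyloxy)-3-methoxyphenyl]-2,2-dimethyl-1,2-oxasilolan-4-yl]acetate | COC(=O)C[C@@H]1C[Si](C)(C)O[C@H]1c1ccc(OCc2ccccc2)c(OC)c1
F4 | step 12 | methyl (3R,4R)-4-[4-(benzyloxy)-3-methoxyphenyl]-4-hydroxy-3-(hydroxymethyl)butanoate | COC(=O)C[C@H](CO)[C@@H](O)c1ccc(OCc2ccccc2)c(OC)c1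
F5 | step 12 | (4R)-4-[(R)-[4-(benzyloxy)-3-methoxyphenyl](hydroxy)methyl]oxolan-2-one | O=C1C[C@H](CO1)[C@@H](O)c1ccc(OCc2ccccc2)c(OC)c1
F6 | step 12 | (4R)-4-[(R)-[4-(benzyloxy)-3-methoxyphenyl][(triethylsilyl)oxy]methyl]oxolan-2-one | O=C1C[C@H](CO1)[C@@H](O[Si](CC)(CC)CC)c1ccc(OCc2ccccc2)c(OC)c1
F7 | step 12 | [(2S,3R)-2-Ar-3-(TBSO-methyl)-7-methoxy-2,3-dihydro-1-benzofuran-5-yl]methanol | COc1cc([C@H]2Oc3c(OC)cc(CO)cc3[C@@H]2CO[Si](C)(C)C(C)(C)C)ccc1OCc1ccccc1
F8 | step 12 | (2S,3R)-2-Ar-5-(bromomethyl)-3-(TBSO-methyl)-7-methoxy-2,3-dihydro-1-benzofuran | COc1cc([C@H]2Oc3c(OC)cc(CBr)cc3[C@@H]2CO[Si](C)(C)C(C)(C)C)ccc1OCc1ccccc1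
F9 | step 12 | (3R,4R)-4-[(R)-Ar(triethylsilyloxy)methyl]-3-(BF-methyl)oxolan-2-one | COc1cc([C@H]2Oc3c(OC)cc(C[C@H]4C(=O)OC[C@@H]4[C@@H](O[Si](CC)(CC)CC)c4ccc(OCc5ccccc5)c(OC)c4)cc3[C@@H]2CO[Si](C)(C)C(C)(C)C)ccc1OCc1ccccc1
F10 | step 10 | BF-methylzinc bromide | COc1cc([C@H]2Oc3c(OC)cc(C[Zn]Br)cc3[C@@H]2CO[Si](C)(C)C(C)(C)C)ccc1OCc1ccccc1
F11 | step 10 | methyl (2Z,4R)-4-[4-(benzyloxy)-3-methoxyphenyl]-2-iodo-4-[(triethylsilyl)oxy]but-2-enoate | COC(=O)/C(I)=C/[C@@H](O[Si](CC)(CC)CC)c1ccc(OCc2ccccc2)c(OC)c1
F12 | step 10 | methyl (2E,4R)-4-Ar-2-(BF-methyl)-4-[(triethylsilyl)oxy]but-2-enoate | COc1cc([C@H]2Oc3c(OC)cc(C/C(C(=O)OC)=C\[C@@H](O[Si](CC)(CC)CC)c4ccc(OCc5ccccc5)c(OC)c4)cc3[C@@H]2CO[Si](C)(C)C(C)(C)C)ccc1OCc1ccccc1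
F0 | step 2 | none | none
F13 | step 6 | methyl (2R,3S)-2-Ar-5-bromo-7-methoxy-2,3-dihydro-1-benzofuran-3-carboxylate (enantiomer of 13) | COc1cc([C@@H]2Oc3c(OC)cc(Br)cc3[C@@H]2C(=O)OC)ccc1OCc1ccccc1
F14 | step 6 | methyl (2R,3R)-2-Ar-5-bromo-7-methoxy-2,3-dihydro-1-benzofuran-3-carboxylate (enantiomer of 14) | COc1cc([C@@H]2Oc3c(OC)cc(Br)cc3[C@H]2C(=O)OC)ccc1OCc1ccccc1
F15 | step 6 | (2S,3S)-2-Ar-5-bromo-7-methoxy-2,3-dihydro-1-benzofuran-3-carboxylic acid | COc1cc([C@H]2Oc3c(OC)cc(Br)cc3[C@@H]2C(=O)O)ccc1OCc1ccccc1
F16 | step 6 | (2R,3R)-2-Ar-5-bromo-7-methoxy-2,3-dihydro-1-benzofuran-3-carboxylic acid | COc1cc([C@@H]2Oc3c(OC)cc(Br)cc3[C@H]2C(=O)O)ccc1OCc1ccccc1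
A1 | alternative 1 | (2E)-3-[3-methoxy-4-(triisopropylsilyloxy)phenyl]prop-2-en-1-yl methyl 2-diazopropanedioate | COC(=O)C(=[N+]=[N-])C(=O)OC/C=C/c1ccc(O[Si](C(C)C)(C(C)C)C(C)C)c(OC)c1
A2 | alternative 1 | methyl 6-exo-[3-methoxy-4-(triisopropylsilyloxy)phenyl]-2-oxo-3-oxabicyclo[3.1.0]hexane-1-carboxylate | COC(=O)[C@@]12C(=O)OC[C@@H]1[C@H]2c1ccc(O[Si](C(C)C)(C(C)C)C(C)C)c(OC)c1
A3 | alternative 2 | 3-[(R)-(tert-butyldimethylsilyloxy)[3-methoxy-4-(triisopropylsilyloxy)phenyl]methyl]cyclobutan-1-one | O=C1CC(C1)[C@@H](O[Si](C)(C)C(C)(C)C)c1ccc(O[Si](C(C)C)(C(C)C)C(C)C)c(OC)c1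
A4 | alternative 2 | (4R)-4-[(R)-(tert-butyldimethylsilyloxy)[3-methoxy-4-(triisopropylsilyloxy)phenyl]methyl]oxolan-2-one | O=C1C[C@H](CO1)[C@@H](O[Si](C)(C)C(C)(C)C)c1ccc(O[Si](C(C)C)(C(C)C)C(C)C)c(OC)c1
A5 | alternative 3 | (2S)-6-bromo-8-methoxy-2-[3-methoxy-4-(triisopropylsilyloxy)phenyl]-2,3-dihydro-4H-chromen-4-one | O=C1C[C@@H](c2ccc(O[Si](C(C)C)(C(C)C)C(C)C)c(OC)c2)Oc2c(OC)cc(Br)cc12
A6 | alternative 3 | methyl (2S,3S)-5-bromo-7-methoxy-2-[3-methoxy-4-(triisopropylsilyloxy)phenyl]-2,3-dihydro-1-benzofuran-3-carboxylate | COc1cc([C@H]2Oc3c(OC)cc(Br)cc3[C@@H]2C(=O)OC)ccc1O[Si](C(C)C)(C(C)C)C(C)C
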